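Gas enters this flask slowly: even an empty solution takes up 7.68 mM min⁻¹. So before I spend more substrate I want to know which change earns its run, Wednesday's doubling of the transfer coefficient or Sunday's doubling of the saturation concentration.

substrate 0.30 M; gas phase 64 mM (held); time 20 min

- the target standing at 20 min, as a percentage of the substrate charged
- concentration of dissolved gas in solution at 5.0 min, in percent of saturation
- the change that raises the amount of target at 20 min, in percent of the substrate charged most ("none" if none brings more than 2 percentage points) (Wednesday's / Sunday's / none)
- amount of target at 20 min, in percent of the substrate charged, after Sunday's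

Gas dissolves, dissolved gas meets substrate to make target, and target turns into over-reaction product. I count turnovers of target. Its half-life of 5.0 min is shorter than the run of 20 min, so the run holds 2.80 turnovers at 0.14 min⁻¹. One minus exp(−turnovers), divided by that rate constant, gives the minutes of steady uptake that stand as target at the end of the run, the holding window:

window = 6.71 min

Substrate consumes dissolved gas pseudo-first-order at 0.600 min⁻¹. The half-life of 1.2 min is shorter than the run, so I take dissolved gas as balanced:

uptake at the charge = 7.68 mM min⁻¹ × 0.600 min⁻¹ / (0.600 min⁻¹ + 0.12 min⁻¹) = 6.40 mM min⁻¹

substrate after that uptake for the whole run = 0.172 M, so late uptake = 5.69 mM min⁻¹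

target = late uptake × window = 12.7 %

Neither change touches the window, so I compare uptakes at the charge. Sunday's gives 12.8 mM min⁻¹ and Wednesday's 11.0 mM min⁻¹. Through the window these reckon to gains of 14 percentage points and 10 points. I commit to the order, not the sizes, and I charge Sunday's. I reckon neither the saturation nor Sunday's amount.

The forecast gives 12.8 %, 16.8 % of saturation, Sunday's as best and 21.4 % after it, on the ground that “Uptake is therefore transfer-limited”. My 12.7 % is less than its 12.8 %.

The simulation gives 12.8 %, 16.9 %, Sunday's with 9 points against 6.1 points for Wednesday's, and 21.8 % after Sunday's.

    gas phase ⇌ dissolved gas, rate k1*(csat - [dissolved gas]) (k1 = 0.12 min⁻¹, csat = 64 mM)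
    substrate + dissolved gas → target (k2 = 2.0 M⁻¹ min⁻¹)
    target → over-reaction product (k3 = 0.14 min⁻¹)

Waiting is another way to spend the next run, so I put the window on the same flask read at 50 min. There it reaches 7.14 min, against 6.71 min at 20 min. That flask keeps 17.3 % of its substrate, which gives a reckoned late uptake of 3.56 mM min⁻¹ and a reckoned target of 8.48 %. The flask read at 50 min holds 9.26 % target, less than the 12.8 % at 20 min, and 73.4 % over-reaction product.

(The rate constants were set for the occasion; the run is a simulation.)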